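If you picture this flask as a catalyst loop fed through a gas film, ask first where it ends and then how fast it gets there.

    catalyst intermediate D → free catalyst + target (k1 = 0.040 /s)
    catalyst intermediate C → catalyst intermediate D (k2 = 5.4 /s)
    reagent + catalyst intermediate B ⇌ catalyst intermediate C (K3 = 22 /M, k3 = 1.1 /M/s)
    substrate + free catalyst → catalyst intermediate A (k4 = 0.96 /M/s)
    catalyst intermediate A → catalyst intermediate B (k5 = 0.18 /s)
    gas ⇌ reagent, rate k6*(csat - [reagent]) (k6 = 4.9 × 10⁻⁴ /s, csat = 200 mM)

substrate 2.2 M; gas 200 mM (held); free catalyst 2.9 mM; time 5.0 h

- target at 5.0 h, in percent of the substrate charged
- the change that raises the amount of target at 5.0 h, in percent of the substrate charged most ("none" if none brings more than 2 percentage points) (maple / oak / alder / none)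
- amount of target at 5.0 h, in percent of the substrate charged, after alder

- maple: doubling the amount of free catalyst, all else as stated
- oak: doubling the transfer coefficient of step 6, all else as stated
- alder: doubling the saturation concentration of gas, all else as stated

**End state.** The cycle hands its catalyst back and the gas is held, so this flask and its neighbour with 0.55 M of substrate both head for target and free catalyst. They can differ in how far they have come by 5.0 h.

**One loop.** At the full substrate charge, a catalyst unit spends 31.2 s on its stops other than the wait for reagent, and that wait shortens as reagent rises. The film delivers in proportion to the gap below saturation. I set the two flows equal and solve the quadratic: reagent stands at 33.8% of saturation. The wait is then 13.5 s. The longest stop, 25.0 s on catalyst intermediate D, marks the resting state.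

**Clearing time.** Divide the substrate charge by that steady flow and you have the clearing time, 9.41 h. While that flow lasts, the fraction converted is elapsed time over clearing time, so I reckon 53.1% for this flask. In the neighbour the clearing time shrinks with the charge to 2.35 h, shorter than the run, so that flask should finish.

**Three changes.** The same quadratic gives 70.2% for maple, 67.5% for alder and 61.5% for oak, so I pick maple. The forecast gives 51%, names maple and puts alder at 66%, “though maple's lead over alder is modest”.

**Simulated run.** The simulation gives 51.3%, with maple the best change at a gain of 18 percentage points, and 65.2% after alder. Set against it, the clearing time reckoned above gave 53.1% for this flask, and the neighbour with 0.55 M of substrate, cleared in a reckoned 2.35 h, reads 100% with 0% of its substrate left. What holds this flask at 51.3% is the reading at 5.0 h rather than later: left until 50.0 h, it reaches 100%, a difference of 49 points.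

The constants belong to no real substance; no experiment stands behind them.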